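**Retrosynthetic overview**
- The strategy rests on the unbranched, saturated C26 acyl chain: it has no functional group between C2 and C26, so it can be assembled at any CH2–CH2 bond. The only ring, the benzene ring of the 2-phenylethyl ester, is bought in and no ring is formed.
- Key disconnection: C9–C10 of the chain (carbonyl carbon = C1), made last by crossed Kolbe electrolysis. Stearic acid supplies the C17 alkyl part and mono-2-phenylethyl sebacate supplies the C1–C9 arm that already bears the ester, each after loss of CO2.
- The half-ester comes from undec-10-enoic acid: esterification with 2-phenylethanol (ester C–O bond first), ozonolysis of the terminal alkene to the C10 aldehyde, then Pinnick oxidation.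
- The same electrolysis also homo-couples each acid, giving a C34 alkane and a C18 diester; these differ from the target in ester count and are removed on silica. The target has no stereocentre and no alkene geometry.

Key step: step 6

Assumption: "phenylethyl" is read as 2-phenylethyl, as the SMILES requires, and the stearic acid is taken to be a pure C18 grade free of palmitic acid, so that no C24 homologue of the target can form.
Remark: steps 4, 5 and 6 are three anodic couplings that run side by side in one electrolysis of a single charge of the half-ester and stearic acid. They are written as separate steps so that each product has its own equation; the products of steps 4 and 5 are separated and not carried on.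

Step 1
Reactants: 1 undec-10-enoic acid; 2 2-phenylethanol
Product: 3 2-phenylethyl undec-10-enoate
Conditions: 1 (1.1 equiv.), TsOH·H2O (5 mol%), PhMe, reflux, Dean–Stark; aq. NaHCO3 wash
Reagents that add atoms: none
Why: Fischer esterification driven to completion by azeotropic removal of water; the isolated terminal alkene is inert to catalytic TsOH, and the slight excess of 1 is washed out with bicarbonate.

Step 2
Reactants: 3 2-phenylethyl undec-10-enoate
Product: 5 2-phenylethyl 10-oxodecanoate, via trioxolane ozonide 4 (not isolated)
Conditions: O3, CH2Cl2, −78 °C, gas feed stopped at the first persistent blue tint, N2 purge; then Me2S, −78 °C → rt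
Reagents that add atoms: ozone, [O-][O+]=O
Why: Criegee ozonolysis: the terminal alkene takes up ozone far faster than the mono-alkylbenzene ring, so stopping at the end point should leave the arene intact, and Me2S reduces the racemic secondary ozonide 4 to aldehyde 5 while the terminal carbon leaves as formaldehyde.

Step 3
Reactants: 5 2-phenylethyl 10-oxodecanoate
Product: 6 10-oxo-10-(2-phenylethoxy)decanoic acid (mono-2-phenylethyl sebacate)
Conditions: NaClO2, NaH2PO4, 2-methyl-2-butene (excess), t-BuOH/H2O, 0 °C → rt
Reagents that add atoms: sodium chlorite, [Na+].[O-]Cl=O
Why: Pinnick oxidation: chlorous acid formed in the phosphate buffer adds to the aldehyde and fragments to the carboxylic acid and HOCl, which 2-methyl-2-butene traps, so the ester and the benzene ring should stay untouched and the half-ester is obtained free of diacid and diester.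

Step 4
Reactants: 7 stearic acid (octadecanoic acid), two molecules
Product: 8 tetratriacontane
Conditions: smooth Pt anode, Pt cathode, undivided cell, KOH (ca. 0.05–0.1 equiv. per CO2H), MeOH, 45–50 °C, ca. 0.25 A cm−2; runs in the cell and charge of step 6, where 7 is present in ca. fourfold excess over 6
Reagents that add atoms: none
Why: Kolbe homo-dimerisation: two stearate ions are each oxidised by one electron at the platinum anode, lose CO2 and the two heptadecyl radicals pair at the electrode surface, which is expected to be the main companion reaction because 7 is the acid in excess; the ester-free hydrocarbon is removed as the non-polar fraction.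

Step 5
Reactants: 6 10-oxo-10-(2-phenylethoxy)decanoic acid, two molecules
Product: 9 bis(2-phenylethyl) octadecanedioate
Conditions: smooth Pt anode, Pt cathode, undivided cell, KOH (ca. 0.05–0.1 equiv. per CO2H), MeOH, 45–50 °C, ca. 0.25 A cm−2; runs in the cell and charge of step 6
Reagents that add atoms: none
Why: Kolbe homo-dimerisation of a half-ester (Brown–Walker type): two 8-(2-phenylethoxycarbonyl)octyl radicals formed by anodic decarboxylation of 6 pair to the C18 diester, a minor pathway kept low by the excess of 7 and removed as the more polar two-ester fraction.

Step 6
Reactants: 6 10-oxo-10-(2-phenylethoxy)decanoic acid; 7 stearic acid (octadecanoic acid)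
Product: 10 phenylethyl n-hexacosanoate (2-phenylethyl hexacosanoate, target)
Conditions: smooth Pt anode, Pt cathode, undivided cell, 7 (ca. 4 equiv.), KOH (ca. 0.05–0.1 equiv. per CO2H), MeOH, 45–50 °C, ca. 0.25 A cm−2, stopped while still weakly acidic; evaporation, SiO2 chromatography (hexane → hexane/EtOAc), recrystallisation
Reagents that add atoms: none
Why: This is a crossed Kolbe electrolysis, the classical anodic chain extension in which a fatty acid is coupled with an alkanedioic acid half-ester. At the smooth platinum anode the adsorbed carboxylates of 6 and 7 each give up one electron and lose CO2, so that the 8-(2-phenylethoxycarbonyl)octyl and heptadecyl radicals arise side by side in high surface concentration and pair to form the C9–C10 sigma bond of the hexacosanoyl chain, while protons are reduced to H2 at the cathode. No ring closes and no stereocentre is created. Two selectivities are needed: cross- over homo-coupling is only statistical, so 7 is used in about fourfold excess to make nearly every radical from 6 meet a heptadecyl partner, and the homo-dimers 8 (no ester, step 4) and 9 (two esters, step 5) are separated from the monoester 10 by polarity on silica; radical coupling over further oxidation to carbocations is favoured because both radicals are primary and unbranched and because smooth platinum, high current density and a weakly acidic methanolic electrolyte are used. The phenethyl ester should survive because the electrolysis is stopped before the medium turns basic, so no methoxide is available for transesterification, and the benzene ring, eight or more atoms from the radical site and screened from the anode by the carboxylate layer, should neither trap the radical nor be oxidised.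

**Compound list**
1 | undec-10-enoic acid | C=CCCCCCCCCC(=O)O | starting material
2 | 2-phenylethanol | OCCc1ccccc1 | starting material
3 | 2-phenylethyl undec-10-enoate | C=CCCCCCCCCC(=O)OCCc1ccccc1 | intermediate
4 | 2-phenylethyl 9-(1,2,4-trioxolan-3-yl)nonanoate (secondary ozonide, racemic, not isolated) | O=C(CCCCCCCCC1OCOO1)OCCc2ccccc2 | intermediate
5 | 2-phenylethyl 10-oxodecanoate | O=CCCCCCCCCC(=O)OCCc1ccccc1 | intermediate
6 | 10-oxo-10-(2-phenylethoxy)decanoic acid (mono-2-phenylethyl sebacate) | OC(=O)CCCCCCCCC(=O)OCCc1ccccc1 | intermediate
7 | stearic acid (octadecanoic acid) | CCCCCCCCCCCCCCCCCC(=O)O | starting material
8 | tetratriacontane (homo-coupling co-product of the electrolysis, separated and not carried on) | CCCCCCCCCCCCCCCCCCCCCCCCCCCCCCCCCC | intermediate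
9 | bis(2-phenylethyl) octadecanedioate (homo-coupling co-product of the electrolysis, separated and not carried on) | O=C(OCCc1ccccc1)CCCCCCCCCCCCCCCCC(=O)OCCc1ccccc1 | intermediate
10 | phenylethyl n-hexacosanoate (2-phenylethyl hexacosanoate) | CCCCCCCCCCCCCCCCCCCCCCCCCC(=O)OCCc1ccccc1 | target

**Step count**
Total steps: 6 (steps 4, 5 and 6 are one electrolysis, so four laboratory operations). Longest linear sequence: 4 steps (1 → 3 → 5 → 6 → 10, through steps 1, 2, 3 and 6).

**Steps most likely to fail**

1. Step 6 (crossed Kolbe electrolysis). The risks are that homo-coupling and two-electron (carbocation) pathways outrun the cross-coupling, that the anode is fouled by poorly soluble hydrocarbon, that the arene is attacked anodically, or that the phenethyl ester is methanolysed if the electrolyte drifts basic. Fallback: setting out from aldehyde 5, a Wittig olefination with the ylide from hexadecyltriphenylphosphonium bromide (NaN(SiMe3)2, THF, −78 °C → rt) would give 2-phenylethyl (Z)-hexacos-10-enoate F1. Hydrogenation of the alkene (H2, Pd/C, EtOAc, rt) would then come back to the route at the target 10; the phenethyl C–O bond is not benzylic and should not be cleaved.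

2. Step 2 (ozonolysis). The risks are over-oxidation, with ozone beginning to attack the benzene ring once the alkene is consumed, or incomplete reduction that leaves peroxidic material to degrade the aldehyde on work-up. Fallback: setting out from alkene 3, dihydroxylation (OsO4 cat., N-methylmorpholine N-oxide, acetone/H2O, rt) would give racemic 2-phenylethyl 10,11-dihydroxyundecanoate F2. Glycol cleavage with NaIO4 (THF/H2O, rt) would come back to the route at aldehyde 5.

3. Step 3 (Pinnick oxidation). The risks are loss of the aldehyde by air oxidation or self-condensation before it is oxidised, or chlorination by hypochlorous acid that escapes the scavenger. Fallback: setting out from 2-phenylethanol 2, slow addition of 2 and pyridine to a threefold excess of commercial decanedioyl dichloride (CH2Cl2, 0 °C) would give 2-phenylethyl 10-chloro-10-oxodecanoate F3. Hydrolysis of the remaining acid chloride (THF/H2O, rt) would come back to the route at half-ester 6; the sebacic acid from the excess reagent would be removed by filtration from cold CH2Cl2 and on silica.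

**Further compounds**
F1 | step 6 | 2-phenylethyl (Z)-hexacos-10-enoate | CCCCCCCCCCCCCCC/C=C\CCCCCCCCC(=O)OCCc1ccccc1
F2 | step 2 | 2-phenylethyl 10,11-dihydroxyundecanoate (racemic) | OCC(O)CCCCCCCCC(=O)OCCc1ccccc1
F3 | step 3 | 2-phenylethyl 10-chloro-10-oxodecanoate | O=C(Cl)CCCCCCCCC(=O)OCCc1ccccc1
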